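Late in Saturday's run Q stood level near 29.7% while L went on falling, and late in Thursday's run Q itself fell, so something was removing Q and taking L with it.

| setting | Saturday's | Thursday's | flask |
|---|---|---|---|
| L | 0.067 M | 0.15 M | 0.10 M |
| D | 0.070 M | 0.070 M | 0.0700 M |
| remark | run made earlier | run made earlier |  |
| time |  |  | 4.0 h |
| volume of the second phase over the first |  |  | 1.0 |

- Saturday's (time / h: Q / %, L / %): 0.250: 5.2, 94.6; 0.667: 16.0, 76.5; 1.33: 25.6, 50.9; 2.00: 29.1, 34.2; 3.00: 30.1, 19.2; 4.00: 29.7, 11.6; 5.00: 29.9, 7.0
- Thursday's (time / h: Q / %, L / %): 0.417: 6.2, 89.3; 0.667: 8.8, 80.2; 0.833: 9.7, 74.1; 1.33: 10.1, 60.0; 2.00: 9.7, 47.3; 3.00: 7.4, 35.2; 5.00: 4.3, 24.7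

(scatter of a reading: 0.3 percentage points)

1. amount of Q at 4.0 h, in percent of the L charged
2. the change that raises the amount of Q at 4.0 h, in percent of the L charged most ("none" if none brings more than 2 percentage points) (north-west / south-east / none)
3. amount of Q at 4.0 h, in percent of the L charged, after south-east

- north-west: doubling the transfer coefficient of D, all else as stated
- south-east: doubling the amount of D, all else as stated

- in the second phase: D; everything else is in the first
- charges count per volume of the first phase; a concentration in a rate is the amount of a species over the volume of its own phase; every rate counts per litre of the first phase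
- the earlier runs hold the two phases in the same ratio of volumes as the flask asked about

1. I began with the main step: one L and one D make one Q. D is the limiting reagent in this flask, 0.0700 M against 0.10 M of L, so this step by itself could bring Q to 70.0% of the L charged.

2. Then I added one step: Q meets L and gives a waste holding two L and one D. So the D spent is half the sum of L lost and Q present. Q is made and removed in proportion to L, so L cancels wherever Q stands level. Saturday's reading at 4.00 h gives 0.654, and Thursday's at 5.00 h gives 0.626. Thursday's Q was still falling at that reading, so its figure was rough. I carried 0.640 as the holding ratio, Q present over D left, where D left means the charge less the D spent.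

3. Then came the feedback. Between the two runs I read about 18.9% of L left in this flask at 4.0 h, so 0.0811 M lost. Leaving Q out of the balance gave 18.8%. Putting that Q back gave 12.8%, and one more round gave 14.7%. The rounds close on 14.3%, my figure.

4. For doubled D I assumed the same ratio, with more D left. Counting the L charged as lost, I reckoned 43.6%. Doubling transfer adds no D to the charge, so I chose south-east.

The forecast, higher than my figure, gave 16% (14% to 18.5%), chose south-east with 36%, and said of doubling transfer “so it gains little”.

The flask gave 16.1%. South-east gained 23 percentage points and north-west 1.2 points, so south-east was best, with 39.5%.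

    E ⇌ D, rate k1*([E] - [D]/K1) per volume of the first phase (partition coefficient = 0.960, kL = 2.90 × 10⁻⁴ s⁻¹)
    L + E → Q (k = 0.00880 M⁻¹ s⁻¹)
    E ⇌ J (K = 2.40, k = 1.40 × 10⁻⁴ s⁻¹)
    L + Q → X (k = 0.00370 M⁻¹ s⁻¹)

With 17% of L left, the ratio puts this flask's level at 13.9%. Q stood above that and was still falling, from 18.3% at 2.00 h to 13.3% at 8.00 h. The run without the passing of L + Q into X holds 55.0% instead of 16.1%, the largest single effect, and 46% of what is missing.

For the neighbour with 0.040 M of L and 8.3% left, the ratio gives a level of 62.6%. That flask held 47.8%, below this level.

The readings were generated by integration on assumed constants; noise was put on by code.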